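**Retrosynthetic overview**

1. Target ⇐ macrocyclic 9,14-diol acetonide. The 11-membered ring is closed last at C1–C14 by an alkenyl triflate/aldehyde Nozaki–Hiyama–Kishi (NHK) reaction; the C9 carbinol comes from reduction of the macrocyclic exo-methylene ketone.
2. C8–C9 ⇐ intermolecular NHK coupling of a bis(enol triflate) with a C9–C14 hydroxy aldehyde cut from (S)-citronellol (brings C12).
3. Both enol triflates (C1 and C8) ⇐ one cyclobutanone, by MeLi-triggered retro-aldol cleavage of C8–C15.
4. Cyclobutanone and cis-fused cyclopentane (second ring) ⇐ intramolecular enone–allene [2+2] photocycloaddition (C7–C16 and C8–C15 bonds).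
5. Photosubstrate ⇐ (S)-carvone (six-membered ring, bought): double α′-alkylation (C4), Criegee rearrangement (C3–O), Wharton enone transposition, α′-hydroxylation (C2–O).

Assumption: positions carry trinervitane numbers (C1=C15 with C17 methyl; C2, C3 carbinols; C4 with C18 methyl; C5–C7; C8=C19; C9; C10–C13 with C20 methyl on C12; C14; C16); carvone numbers are used up to compound 10.
Assumption: metalated species (enolates, alkoxides, organochromium and organonickel intermediates) are not numbered; every neutral intermediate of a telescoped step is.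

**Steps**

Step 1
Reactants: 1 but-3-yn-1-ol
Product: 3 penta-3,4-dien-1-ol, via Mannich base 2 (not isolated)
Conditions: (CH2O)n, i-Pr2NH, CuBr (0.5 equiv), 1,4-dioxane, reflux
Reagents that add atoms: paraformaldehyde, C=O
Why: Crabbé homologation, in which a copper-mediated alkyne–formaldehyde–amine (Mannich) coupling is followed by a 1,5-hydride shift that expels the imine and leaves the terminal allene; no stereocentre is formed.

Step 2
Reactants: 3 penta-3,4-dien-1-ol
Product: 4 5-iodopenta-1,2-diene
Conditions: PPh3, I2, imidazole, CH2Cl2, 0 °C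
Reagents that add atoms: iodine, [I][I]
Why: Appel-type iodination, an SN2 displacement of the primary alkoxyphosphonium by iodide that leaves the allene untouched.

Step 3
Reactants: 5 (S)-carvone
Product: 6 6-methylcarvone
Conditions: LiN(i-Pr)2, THF, −78 °C; MeI, −78 → 0 °C
Reagents that add atoms: iodomethane, CI
Why: kinetic α′-enolate alkylation of the enone; the new C6 centre (both epimers) is planarised again in step 4, so only the bought C5 centre matters.

Step 4
Reactants: 6 6-methylcarvone; 4 5-iodopenta-1,2-diene
Product: 7 (5R,6R)-6-methyl-6-(penta-3,4-dienyl)carvone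
Conditions: LiN(i-Pr)2, THF/HMPA, −78 °C; then 4 (1.5 equiv), −78 → 0 °C
Reagents that add atoms: none
Why: second kinetic α′-enolate alkylation, in which the iodide approaches the tetrasubstituted enolate anti to the C5 isopropenyl group, so the chain ends trans and the methyl cis to it, fixing the quaternary centre (C4 of the target).

Step 5
Reactants: 7 dialkylated carvone
Product: 9 (5S,6R)-5-acetoxy-2,6-dimethyl-6-(penta-3,4-dienyl)cyclohex-2-enone, via methoxy hydroperoxide 8 (not isolated)
Conditions: O3, CH2Cl2/MeOH, −78 °C (Sudan Red 7B end point); then Ac2O, Et3N, DMAP, 0 → 25 °C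
Reagents that add atoms: ozone, [O-][O+]=O; methanol, CO
Why: chemoselective ozonolysis of the electron-rich isopropenyl group (enone and allene react far more slowly) followed by Criegee rearrangement of the acetylated α-methoxy hydroperoxide, in which C5 migrates to oxygen with retention and so carries the bought configuration into the C3–O bond of the target.

Step 6
Reactants: 9 acetoxy enone
Product: 10 epoxy ketone
Conditions: t-BuOOH, DBU, CH2Cl2, 0 → 25 °C
Reagents that add atoms: tert-butyl hydroperoxide, CC(C)(C)OO
Why: Weitz–Scheffer nucleophilic epoxidation of the enone (acetate and allene are inert), expected anti to the acetoxy group; the epoxide configuration is erased in step 8.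

Step 7
Reactants: 10 epoxy ketone
Product: 12 cyclohexene-1,5-diol, via acetoxy allylic alcohol 11 (not isolated)
Conditions: N2H4·H2O, AcOH (cat.), MeOH, 0 → 25 °C; then K2CO3, 25 °C
Reagents that add atoms: none
Why: Wharton transposition (hydrazone, epoxide opening to an alkenyl diazene, loss of N2) moves the oxygen to C1 and the alkene to C15=C16, and methanolysis then frees the C3 hydroxyl at a stage without a ketone, so neither retro-aldol nor β-elimination can occur.

Step 8
Reactants: 12 cyclohexene-1,5-diol
Product: 13 transposed hydroxy enone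
Conditions: MnO2 (activated, excess), CH2Cl2, 25 °C
Reagents that add atoms: none
Why: MnO2 oxidises only the allylic alcohol, giving the 4,4-disubstituted enone whose β-carbon (C16) lies next to the quaternary centre.

Step 9
Reactants: 13 hydroxy enone
Product: 14 trans-5,6-dihydroxy enone
Conditions: LiN(i-Pr)2 (2.3 equiv), THF, −78 °C (inverse addition); MoO5·pyridine·HMPA, −78 → −30 °C
Reagents that add atoms: MoO5·pyridine·HMPA (MoOPH), O=[Mo]12(OO1)OO2.c1ccncc1.CN(C)P(=O)(N(C)C)N(C)C
Why: enolate α′-hydroxylation of the alkoxide–enolate dianion (an alkoxide cannot be eliminated) with MoO5·pyridine·HMPA as the electrophilic oxygen source, with oxygen delivered anti to the neighbouring C3 alkoxide, which gives the trans-2,3-diol and sets C2.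

Step 10
Reactants: 14 dihydroxy enone
Product: 15 acetonide enone
Conditions: 2-methoxypropene, PPTS (cat.), CH2Cl2, 0 °C
Reagents that add atoms: 2-methoxypropene, COC(C)=C
Why: acid-catalysed acetal exchange protects the trans-diol as an acetonide that survives the base, organometallic and oxidation steps and is removed by mild acid at the end.

Step 11
Reactants: 15 acetonide enone
Product: 16 methylenecyclobutane photoadduct
Conditions: hν (366 nm, uranium-glass filter), degassed cyclohexane (5 mM), 15 °C
Reagents that add atoms: none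
Why: intramolecular enone–allene [2+2] photocycloaddition, in which the triplet enone β-carbon (C16) bonds to the nearer allene carbon (C7) through a five-membered ring (rule of five) and the 1,4-diradical closes C15–C8; the tether on C4 enforces the cis-hydrindane (sets C16) and the cyclobutane forces C8 cis to C15 (sets C7).

Step 12
Reactants: 16 photoadduct
Product: 18 cyclobutanone, via ozonide 17 (not isolated)
Conditions: O3, CH2Cl2, −78 °C; then Me2S, −78 → 20 °C
Reagents that add atoms: ozone, [O-][O+]=O
Why: ozonolysis of the only remaining C=C with reductive work-up, run without alcohol so that the strained, non-enolisable 1,3-diketone is not opened by retro-Claisen attack.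

Step 13
Reactants: 18 cyclobutanone
Product: 20 bis(enol triflate), via ring enol triflate 19 (not isolated)
Conditions: MeLi (1.05 equiv), THF, −78 °C; PhNTf2 (2.4 equiv), −78 → −40 °C; then KN(SiMe3)2 (1.1 equiv), −78 °C
Reagents that add atoms: methyllithium, [Li]C; N-phenylbis(trifluoromethanesulfonimide), O=S(=O)(N(c1ccccc1)S(=O)(=O)C(F)(F)F)C(F)(F)F
Why: MeLi adds to the strained cyclobutanone rather than to the doubly α-branched cyclohexanone, the β-keto cyclobutoxide undergoes strain-driven retro-aldol cleavage of C8–C15, and the regiodefined C1 enolate is O-triflated; kinetic deprotonation of the new methyl ketone at CH3 and a second triflation give the 1,1-disubstituted enol triflate without touching C7.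

Step 14
Reactants: 21 (S)-citronellol
Product: 23 (S)-6-hydroxy-4-methylhexanal, via ozonide 22 (not isolated)
Conditions: O3, CH2Cl2, −78 °C; then Me2S, −78 → 20 °C
Reagents that add atoms: ozone, [O-][O+]=O
Why: ozonolysis of the trisubstituted alkene with reductive work-up; the bought C12 stereocentre is not touched.

Step 15
Reactants: 20 bis(enol triflate); 23 (S)-6-hydroxy-4-methylhexanal
Product: 24 C8–C9 coupled diol
Conditions: CrCl2 (6 equiv), NiCl2 (2 mol %), DMSO, 25 °C
Reagents that add atoms: none
Why: Nozaki–Hiyama–Kishi coupling, in which zerovalent nickel inserts much faster into the unhindered 1,1-disubstituted enol triflate than into the tetrasubstituted one and the alkenylchromium adds to the aldehyde; the C9 carbinol (both epimers) is oxidised in step 16.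

Step 16
Reactants: 24 coupled diol
Product: 25 keto aldehyde
Conditions: Dess–Martin periodinane (2.5 equiv), NaHCO3, CH2Cl2, 0 → 25 °C
Reagents that add atoms: none
Why: Dess–Martin oxidation converts the primary alcohol into the aldehyde and the allylic alcohol into the exo-methylene ketone in one buffered operation that leaves acetonide, triflate and C7 untouched.

Step 17
Reactants: 25 keto aldehyde
Product: 27 macrocyclic 14-hydroxy-9-ketone, via silyl ether 26 (not isolated)
Conditions: undivided cell, Al anode, nickel-foam cathode, constant current (5 mA); CrCl2 (20 mol %), NiCl2(MeOCH2CH2OMe) (5 mol %), TMSCl (3 equiv), LiCl, DMF, 25 °C, 25 added over 12 h (final 2 mM); then 10% aq. citric acid, THF, 0 °C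
Reagents that add atoms: none
Why: Proposed new method: a chromium-electrocatalytic Nozaki–Hiyama–Kishi macrocyclisation of a tetrasubstituted cycloalkenyl triflate, in which the cathode keeps regenerating divalent chromium and zerovalent nickel, zerovalent nickel inserts into the C1–OTf bond, the alkenyl group passes to trivalent chromium and adds to the tethered aldehyde (the ketone is not attacked), and TMSCl releases chromium from the alkoxide so that the active species stay dilute and ring closure beats oligomerisation; the closest known reactions are intermolecular electrochemical NHK couplings of alkenyl halides and stoichiometric CrCl2/NiCl2 macrocyclisations, and C14 is expected to be set by the tether delivering the aldehyde with its oxygen turned away from the C2 acetonide oxygen and the C12 methyl pseudo-equatorial.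

Step 18
Reactants: 27 macrocyclic hydroxy ketone
Product: 28 macrocyclic 9,14-diol acetonide
Conditions: NaBH4, CeCl3·7H2O, MeOH, −78 °C
Reagents that add atoms: none
Why: Luche reduction (1,2-selective) of the exo-methylene ketone, with hydride expected to add from the exposed outer face of the macrocyclic enone, anti to the hydrindane, which sets the C9 carbinol by substrate control.

Step 19
Reactants: 28 macrocyclic diol acetonide
Product: 30 target diacetate CNP0286573.1, via diacetate acetonide 29 (not isolated)
Conditions: Ac2O, pyridine, DMAP (cat.), CH2Cl2, 0 → 25 °C; then AcOH/H2O (4:1), 40 °C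
Reagents that add atoms: acetic anhydride, CC(=O)OC(C)=O
Why: acetylation of both allylic alcohols, then hydrolysis of the strained trans-fused acetonide by aqueous acetic acid, which does not cleave the allylic acetates.

**Compound list**

1 | but-3-yn-1-ol | C#CCCO | starting material
2 | 5-(diisopropylamino)pent-3-yn-1-ol (Mannich base) | CC(C)N(C(C)C)CC#CCCO | intermediate
3 | penta-3,4-dien-1-ol | C=C=CCCO | intermediate
4 | 5-iodopenta-1,2-diene | C=C=CCCI | intermediate
5 | (S)-(+)-carvone, (5S)-2-methyl-5-(prop-1-en-2-yl)cyclohex-2-en-1-one | CC1=CC[C@H](C(C)=C)CC1=O | starting material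
6 | 6-methylcarvone, (5S)-2,6-dimethyl-5-(prop-1-en-2-yl)cyclohex-2-en-1-one, both C6 epimers | CC1=CC[C@H](C(C)=C)C(C)C1=O | intermediate
7 | (5R,6R)-2,6-dimethyl-6-(penta-3,4-dien-1-yl)-5-(prop-1-en-2-yl)cyclohex-2-en-1-one; 6-methyl cis to isopropenyl | C=C=CCC[C@]1(C)[C@@H](C(C)=C)CC=C(C)C1=O | intermediate
8 | α-methoxy hydroperoxide of 7; isopropenyl replaced by C(CH3)(OCH3)OOH, epimers at that carbon | C=C=CCC[C@]1(C)[C@@H](C(C)(OC)OO)CC=C(C)C1=O | intermediate
9 | (5S,6R)-5-acetoxy-2,6-dimethyl-6-(penta-3,4-dien-1-yl)cyclohex-2-en-1-one; acetoxy cis to 6-methyl | C=C=CCC[C@]1(C)[C@@H](OC(C)=O)CC=C(C)C1=O | intermediate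
10 | 2,3-epoxide of 9; epoxide oxygen trans to the acetoxy group | C=C=CCC[C@]1(C)[C@@H](OC(C)=O)C[C@@H]2O[C@]2(C)C1=O | intermediate
11 | 5-acetoxy-2,4-dimethyl-4-(penta-3,4-dien-1-yl)cyclohex-2-en-1-ol; acetoxy cis to 4-methyl, 1-OH trans to acetoxy | C=C=CCC[C@]1(C)[C@@H](OC(C)=O)C[C@H](O)C(C)=C1 | intermediate
12 | 2,4-dimethyl-4-(penta-3,4-dien-1-yl)cyclohex-2-ene-1,5-diol; 5-OH cis to 4-methyl, 1-OH trans to 5-OH | C=C=CCC[C@]1(C)[C@@H](O)C[C@H](O)C(C)=C1 | intermediate
13 | 5-hydroxy-2,4-dimethyl-4-(penta-3,4-dien-1-yl)cyclohex-2-en-1-one; 5-OH cis to 4-methyl | C=C=CCC[C@]1(C)[C@@H](O)CC(=O)C(C)=C1 | intermediate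
14 | 5,6-dihydroxy-2,4-dimethyl-4-(penta-3,4-dien-1-yl)cyclohex-2-en-1-one; trans-5,6-diol, 5-OH cis to 4-methyl | C=C=CCC[C@]1(C)[C@@H](O)[C@H](O)C(=O)C(C)=C1 | intermediate
15 | 5,6-O-isopropylidene acetal (acetonide) of 14 | C=C=CCC[C@]1(C)[C@H]2OC(C)(C)O[C@@H]2C(=O)C(C)=C1 | intermediate
16 | photoadduct: 2,3-O-isopropylidene cis-hydrindan-1-one with a cyclobutane through C7, C16, C15 and C8(=C19H2); H-7, H-16, C17 and C18 methyls on one face | C=C1[C@@H]2CC[C@]3(C)[C@H]4OC(C)(C)O[C@@H]4C(=O)[C@@]1(C)[C@H]23 | intermediate
17 | ozonide (spiro-1,2,4-trioxolane at C8) of 16 | C1OOC2(O1)[C@@H]3CC[C@]4(C)[C@H]5OC(C)(C)O[C@@H]5C(=O)[C@@]2(C)[C@H]34 | intermediate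
18 | cyclobutanone: C8 ketone in place of the C8=C19 methylene of 16 | O=C1[C@@H]2CC[C@]3(C)[C@H]4OC(C)(C)O[C@@H]4C(=O)[C@@]1(C)[C@H]23 | intermediate
19 | cis-hydrindene C1 enol triflate (C1=C15) with C7 acetyl (H-7 cis to H-16) and 2,3-acetonide | CC(=O)[C@@H]1CC[C@]2(C)[C@H]3OC(C)(C)O[C@@H]3C(OS(=O)(=O)C(F)(F)F)=C(C)[C@H]12 | intermediate
20 | bis(enol triflate): C1–OTf (C1=C15) and C8–OTf (C8=C19H2) | C=C(OS(=O)(=O)C(F)(F)F)[C@@H]1CC[C@]2(C)[C@H]3OC(C)(C)O[C@@H]3C(OS(=O)(=O)C(F)(F)F)=C(C)[C@H]12 | intermediate
21 | (S)-(−)-citronellol, (3S)-3,7-dimethyloct-6-en-1-ol | C[C@@H](CCC=C(C)C)CCO | starting material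
22 | ozonide (1,2,4-trioxolane) of 21 | C[C@@H](CCC1OOC(C)(C)O1)CCO | intermediate
23 | (S)-6-hydroxy-4-methylhexanal | C[C@@H](CCC=O)CCO | intermediate
24 | C8–C9 coupled product: C9 secondary allylic alcohol (both epimers), C14 primary alcohol, C1 enol triflate, 2,3-acetonide | C=C(C(O)CC[C@H](C)CCO)[C@@H]1CC[C@]2(C)[C@H]3OC(C)(C)O[C@@H]3C(OS(=O)(=O)C(F)(F)F)=C(C)[C@H]12 | intermediate
25 | keto aldehyde: C9 ketone (exo-methylene enone), C14 aldehyde, C1 enol triflate | C=C(C(=O)CC[C@H](C)CC=O)[C@@H]1CC[C@]2(C)[C@H]3OC(C)(C)O[C@@H]3C(OS(=O)(=O)C(F)(F)F)=C(C)[C@H]12 | intermediate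
26 | 14-O-trimethylsilyl ether of 27 | C=C1C(=O)CC[C@H](C)C[C@H](O[Si](C)(C)C)C2=C(C)[C@@H]3[C@H]1CC[C@]3(C)[C@H]4OC(C)(C)O[C@H]24 | intermediate
27 | macrocycle (11-membered ring closed): 14-hydroxy-9-oxo-trinervita-1(15),8(19)-diene 2,3-acetonide | C=C1C(=O)CC[C@H](C)C[C@H](O)C2=C(C)[C@@H]3[C@H]1CC[C@]3(C)[C@H]4OC(C)(C)O[C@H]24 | intermediate
28 | trinervita-1(15),8(19)-diene-2,3,9,14-tetraol 2,3-acetonide | C=C1[C@H](O)CC[C@H](C)C[C@H](O)C2=C(C)[C@@H]3[C@H]1CC[C@]3(C)[C@H]4OC(C)(C)O[C@H]24 | intermediate
29 | 9,14-diacetate of 28 | C=C1[C@H](OC(C)=O)CC[C@H](C)C[C@H](OC(C)=O)C2=C(C)[C@@H]3[C@H]1CC[C@]3(C)[C@H]4OC(C)(C)O[C@H]24 | intermediate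
30 | CNP0286573.1, trinervita-1(15),8(19)-diene-2,3,9,14-tetraol 9,14-diacetate | C=C1[C@H](OC(C)=O)CC[C@H](C)C[C@H](OC(C)=O)C2=C(C)[C@@H]3[C@H]1CC[C@]3(C)[C@@H](O)[C@@H]2O | target

**Step count and risks**

Total steps: 19. Longest linear sequence: 17 (steps 1, 2, 4–13 and 15–19, from but-3-yn-1-ol); the chain from (S)-carvone is 16 steps and the chain from (S)-citronellol is 6.

The three steps most likely to fail:

Step 7. Hydrazone formation on the hindered, α-quaternary epoxy ketone may stall. The fallback sets out from 9 and leaves out step 6. Luche reduction (NaBH4, CeCl3·7H2O, MeOH, −78 °C) gives 5-acetoxy-2,6-dimethyl-6-(penta-3,4-dien-1-yl)cyclohex-2-en-1-ol F1 as carbinol epimers. Ph3SiOReO3 (2 mol %, Et2O, −50 → 0 °C) then moves the hydroxyl from the neopentyl carbon to the other allyl terminus by a [3,3] perrhenate shift, the known 1,3-transposition of allylic alcohols. This comes back to the route at 11 (both carbinol epimers converge in step 8), and the acetate methanolysis of step 7 follows.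

Step 13. MeLi must choose the cyclobutanone over the cyclohexanone, and the enolate must be trapped before it equilibrates. The fallback sets out from 16 and bypasses step 12. Mukaiyama hydration (Co(acac)2, PhSiH3, O2, THF, 0 °C) puts hydrogen on C19 and oxygen on C8 and gives tertiary cyclobutanol F2 without any carbonyl addition. KN(SiMe3)2 (1.0 equiv, THF, −78 °C) then forms the same cyclobutoxide, and retro-aldol cleavage with PhNTf2 trapping comes back to the route at 19. The second triflation of step 13 follows.

Step 17. This is the new macrocyclisation; the hindered triflate may not turn over under catalytic electrochemical conditions, or oligomers may form. The fallback uses stoichiometric chromium chemistry and closes the ring at the other carbinol. It sets out from 19 (step 13 stopped after the first triflation). CrCl2/NiCl2 (cat.) coupling in DMSO with (S)-citronellal F3 gives allylic alcohol F4 (C14 epimers separable). KN(SiMe3)2 (2.1 equiv) and PhNTf2 at −78 °C turn the methyl ketone into enol triflate F5. OsO4 (cat.)/NMO, then NaIO4, cleave only the trisubstituted alkene to aldehyde F6. CrCl2 (10 equiv)/NiCl2 (cat.) in DMSO/THF at 2 mM then closes the ring at C8–C9 and comes back to the route at 28; step 19 follows.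

**Further compounds**

F1 | step 7 | 5-acetoxy-2,6-dimethyl-6-(penta-3,4-dien-1-yl)cyclohex-2-en-1-ol, carbinol epimers | C=C=CCC[C@]1(C)[C@@H](OC(C)=O)CC=C(C)C1O
F2 | step 13 | tertiary cyclobutanol: C8 bears OH and the C19 methyl in place of the methylene of 16 | CC1(O)[C@@H]2CC[C@]3(C)[C@H]4OC(C)(C)O[C@@H]4C(=O)[C@@]1(C)[C@H]23
F3 | step 17 | (S)-citronellal | C[C@@H](CCC=C(C)C)CC=O
F4 | step 17 | C1–C14 coupled allylic alcohol with C7 acetyl and the citronellyl alkene | CC(=O)[C@@H]1CC[C@]2(C)[C@H]3OC(C)(C)O[C@@H]3C([C@@H](O)C[C@@H](C)CCC=C(C)C)=C(C)[C@H]12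
F5 | step 17 | C8 enol triflate (C8=C19H2) of F4 | C=C(OS(=O)(=O)C(F)(F)F)[C@@H]1CC[C@]2(C)[C@H]3OC(C)(C)O[C@@H]3C([C@@H](O)C[C@@H](C)CCC=C(C)C)=C(C)[C@H]12
F6 | step 17 | C9 aldehyde from F5 | C=C(OS(=O)(=O)C(F)(F)F)[C@@H]1CC[C@]2(C)[C@H]3OC(C)(C)O[C@@H]3C([C@@H](O)C[C@@H](C)CCC=O)=C(C)[C@H]12
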